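The data were generated by integration for substances that don't exist; the scatter is artificial.

- We cannot read the ratio at 4.0 s from any run, because the earliest reading, at 0.333 min, comes later: the first time is 0.200 of the second.

the same everywhere: gas 77 mM (held)
- epsilon: substrate 0.62 M; first nucleophile 0.31 M; run made earlier
- eta: substrate 0.62 M; first nucleophile 0.46 M; run made earlier
- alpha: substrate 0.31 M; first nucleophile 0.62 M; run made earlier
- flask: substrate 0.62 M; first nucleophile 0.620 M; time 6.0 min

| run | time / min | target / % | other capture product / % |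
|---|---|---|---|
| epsilon | 0.333 | 5.8 | 11.0 |
| epsilon | 1.00 | 8.1 | 32.6 |
| epsilon | 1.50 | 7.3 | 43.6 |
| epsilon | 2.50 | 3.9 | 55.9 |
| epsilon | 4.00 | 1.1 | 63.8 |
| epsilon | 5.00 | 0.6 | 65.3 |
| epsilon | 6.00 | 0.7 | 66.5 |
| eta | 0.333 | 7.5 | 9.9 |
| eta | 1.00 | 11.4 | 30.5 |
| eta | 1.50 | 10.6 | 41.6 |
| eta | 2.50 | 5.9 | 54.4 |
| eta | 4.00 | 2.5 | 62.8 |
| eta | 5.00 | 1.4 | 65.3 |
| eta | 6.00 | 0.9 | 66.5 |
| alpha | 0.500 | 11.6 | 14.3 |
| alpha | 0.833 | 13.2 | 24.7 |
| alpha | 1.50 | 12.8 | 39.1 |
| alpha | 3.00 | 6.2 | 57.3 |
| alpha | 6.00 | 0.7 | 67.3 |

(each reading ± 0.3 percentage points)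

- ratio of target to other capture product at 4.0 s
- ratio of target to other capture product at 30 s
- ratio of target to other capture product at 6.0 min

- the numbers in the tables scatter with a standard deviation of 0.3 percentage points
- at the start none of the gas is in solution

- The bench rule we try says that, at one clock time and with gas held at 77 mM, target over other capture product goes in proportion to c(first nucleophile).
- We test it by dividing that ratio by c(first nucleophile): at 1.50 min the epsilon, eta and alpha runs give 0.540 /M, 0.554 /M and 0.528 /M, though alpha holds 0.31 M of substrate against 0.62 M.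
- We carry the quotient read at 30 s, 1.31 /M in the alpha run: the capture ratio per molar of first nucleophile at that clock time, a selectivity factor.
- Multiplied by the flask's 0.620 M, it gives our reckoning for the flask at 30 s: 0.811.
- The quotient falls with the clock, from 1.70 /M at 0.333 min in the epsilon run to 0.540 /M at 1.50 min, so a value read at one time serves that time.
- Going back towards 4.0 s, we expect the flask's ratio to lie above 1.05, and we commit to that floor, not to a figure.
- The late end has its own border: the epsilon target reading at 6.00 min is 2.33 times the scatter, so our mean of the quotients from the three runs gives the flask about 0.0166 at 6.0 min, held loosely.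
- The forecast gives 4 (1.8 to 9), 0.82 (0.72 to 0.93) and 0.018 (0.009 to 0.03), reading that “the other product waits for gas to dissolve”.
- The simulation gives the flask 2.40 at 4.0 s, 0.820 at 30 s and 0.0175 at 6.0 min.

    substrate → intermediate (k = 0.0130 /s)
    first nucleophile + intermediate ⇌ target (K = 15.0 /M, k = 0.360 /M/s)
    second nucleophile + intermediate → other capture product (k = 3.60 /M/s)
    intermediate → solvolysis product (k = 0.0270 /s)
    substrate ⇌ dormant form (K = 6.60, k = 0.00490 /s)
    gas ⇌ second nucleophile, rate k6*(csat - [second nucleophile]) (kL = 0.170 /s)

- At 30 s the flask stands at 0.820 against our 0.811. A neighbouring flask changes one setting, 0.37 M of first nucleophile in place of 0.620 M, and the same factor gives it 0.485; its simulated ratio at 30 s is 0.504. At 6.00 min that neighbour holds target 0.540% and other capture product 66.9%, a ratio of 0.00808.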